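10.2% of the charge stood as open dimer, on average, over the 7 readings of the larch run, and you want to know what that figure becomes in this flask, charged at twice the strength.

| flask | substrate | remark | time |
|---|---|---|---|
| larch | 0.10 M | run made earlier |  |
| flask | 0.20 M |  | 15 d |

- larch (time / d: open dimer / %, ring / %): 0.250: 10.9, 56.2; 0.625: 9.6, 71.4; 1.25: 10.8, 76.3; 2.08: 9.6, 78.6; 2.50: 10.8, 79.4; 4.00: 10.5, 84.7; 5.00: 9.5, 85.6

(each reading ± 1 percentage point)

- in percentages every species weighs as the substrate in it: one open dimer counts as two
- in percentages every species weighs as the substrate in it: one open trimer counts as three
- the earlier runs were read with a standard deviation of 1 percentage point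
- steps under discussion: substrate + open dimer -> open trimer; substrate -> ring; 2 substrate -> open dimer; substrate <-> dormant form

1. when, up to 15 d, the flask holds most open dimer
2. the amount of open dimer, in percent of the substrate charged, at that time
3. earliest time at which at least nineteen twentieths of that best amount are there, in d
4. latest time at which they still are, in d

Substrate can close to ring, pair to open dimer, or park as dormant form and come back, and open dimer can take up substrate to give open trimer. The larch run sorts these onto rungs. The fastest rung is well under way at 0.250 d, with ring at 56.2%, and open dimer then stays between 9.5% and 10.9%, a spread that a scatter of 1 percentage point covers. On the next rung ring creeps from 76.3% at 1.25 d to 85.6% at 5.00 d, which I read as substrate returning from the dormant form. Loss to open trimer does not show clearly in these readings.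

Now compare rates at one moment. Pairing goes with the square of the substrate and closing with its first power, so their ratio, a selectivity factor, follows the substrate present. As the fraction of charge left drifts down, that ratio falls along the same path in both flasks, scaled by the charge. My rule is therefore to scale the dimer ratio, open dimer over the rest of the charge, with the charge. The larch run gives 0.114, so this flask gets 0.228, or 18.6% of its charge.

The forecast stands lower than my figure, at 17.5% near 0.4 d, with its window from 0.2 d to 2.5 d. It warns: “The late-time numbers are therefore very uncertain”.

This flask gives 16.9% at 0.277 d, and its window runs from 0.149 d to 1.44 d.

    substrate + open dimer → open trimer (k = 0.590 L mol⁻¹ h⁻¹)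
    substrate → ring (k = 0.190 h⁻¹)
    2 substrate → open dimer (k = 0.340 L mol⁻¹ h⁻¹)
    substrate ⇌ dormant form (K = 2.00, k = 0.0380 h⁻¹)

At that best time this flask also holds 5.72% as open trimer. Its dimer ratio there is 0.203, lower than the 0.228 reckoned. A neighbour flask charged at 0.12 M scales from the larch run to a dimer ratio of 0.137, which means 12.0% of its charge, and its best stands at 12.3%.

(The runs are calculated from invented constants.)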